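**Retrosynthetic overview**
1. Target 23 comes from the tris-MOM flavan 22 by mild acid cleavage of three MOM ethers. The pyran ring of 22 is the only ring made in the route and is closed second to last, by Mitsunobu etherification (inversion) of the (S)-1,3-diarylpropanol 21.
2. 21 comes from the saturated ketone 19 by Ru-catalysed asymmetric transfer hydrogenation and deallylation; 19 comes from chalcone 17 by copper hydride conjugate reduction.
3. Key C–C bond: Claisen–Schmidt aldol condensation of the ring B methyl ketone 12 with the ring A aldehyde 15.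
4. 12 comes from 5-bromovanillin through 2,3-dibromo-4,5-dihydroxybenzaldehyde and two sequential halogen–metal exchange/copper-mediated prenylations; 15 comes from 2,4-dihydroxybenzaldehyde.
5. Both benzene rings are bought; ring order is therefore only: chroman heterocycle (step 16).

Assumption: the stereodescriptor in the SMILES is (2R), which agrees with the name. The carbinol centre in 5–11 is racemic and is erased in step 9.

**Route**

Step 1
Reactants: 1 5-bromovanillin (3-bromo-4-hydroxy-5-methoxybenzaldehyde)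
Product: 2 2,3-dibromo-4-hydroxy-5-methoxybenzaldehyde
Conditions: Br2 (1.2 equiv), Fe powder (cat.), NaOAc, AcOH, rt
Reagents that add atoms: bromine, BrBr
Why: Electrophilic aromatic bromination goes to the free position para to the methoxy group, the other free position being squeezed between CHO and OMe.

Step 2
Reactants: 2 2,3-dibromo-4-hydroxy-5-methoxybenzaldehyde
Product: 3 2,3-dibromo-4,5-dihydroxybenzaldehyde
Conditions: BBr3 (2.5 equiv), CH2Cl2, −78 °C → rt; then H2O
Reagents that add atoms: none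
Why: Lewis-acid cleavage of an aryl methyl ether (BBr3 demethylation) is clean on guaiacol-type aldehydes and there is nothing else in 2 for it to attack.

Step 3
Reactants: 3 2,3-dibromo-4,5-dihydroxybenzaldehyde
Product: 4 2,3-dibromo-4,5-bis(methoxymethoxy)benzaldehyde
Conditions: NaH (2.4 equiv), MOMCl (2.6 equiv), DMF, 0 °C → rt
Reagents that add atoms: chloromethyl methyl ether (MOMCl), COCCl
Why: Williamson-type O-alkylation of both phenoxides gives base- and organometal-stable MOM ethers.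

Step 4
Reactants: 4 2,3-dibromo-4,5-bis(methoxymethoxy)benzaldehyde
Product: 5 (±)-1-[2,3-dibromo-4,5-bis(methoxymethoxy)phenyl]ethanol
Conditions: MeMgBr (1.2 equiv), THF, −78 → 0 °C; then H2O
Reagents that add atoms: methylmagnesium bromide, C[Mg]Br
Why: Grignard addition to the aldehyde is much faster than any Br/Mg exchange at this temperature and installs the future acetyl carbon.

Step 5
Reactants: 5 (±)-1-[2,3-dibromo-4,5-bis(methoxymethoxy)phenyl]ethanol
Product: 6 (±)-tert-butyl{1-[2,3-dibromo-4,5-bis(methoxymethoxy)phenyl]ethoxy}dimethylsilane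
Conditions: TBSCl (1.5 equiv), imidazole (3 equiv), DMF, rt → 40 °C
Reagents that add atoms: tert-butyldimethylsilyl chloride (TBSCl), CC(C)(C)[Si](C)(C)Cl
Why: Silylation masks the only acidic proton so that the two aryl–metal steps that follow are not quenched.

Step 6
Reactants: 6 (±)-tert-butyl{1-[2,3-dibromo-4,5-bis(methoxymethoxy)phenyl]ethoxy}dimethylsilane
Product: 8 (±)-{1-[2-bromo-4,5-bis(methoxymethoxy)-3-(3-methylbut-2-en-1-yl)phenyl]ethoxy}(tert-butyl)dimethylsilane, via arylmagnesium chloride 7 (not isolated)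
Conditions: i-PrMgCl·LiCl (1.1 equiv), THF, −15 → 0 °C, 2 h; then CuBr·SMe2 (10 mol %), prenyl bromide (1.5 equiv), −15 → 0 °C
Reagents that add atoms: prenyl bromide (1-bromo-3-methylbut-2-ene), CC(C)=CCBr
Why: Br/Mg exchange (Knochel type) is expected at the bromine ortho to the chelating OMOM group and gives an ortho-bromoaryl Grignard that does not lose MgBrCl to an aryne at this temperature; copper-catalysed allylic substitution then occurs at the unhindered primary carbon of prenyl bromide. Should some exchange occur at the other bromine, that isomer also ends as 10 after step 7.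

Step 7
Reactants: 8 (±)-{1-[2-bromo-4,5-bis(methoxymethoxy)-3-(3-methylbut-2-en-1-yl)phenyl]ethoxy}(tert-butyl)dimethylsilane
Product: 10 (±)-{1-[4,5-bis(methoxymethoxy)-2,3-bis(3-methylbut-2-en-1-yl)phenyl]ethoxy}(tert-butyl)dimethylsilane, via aryllithium 9 (not isolated)
Conditions: n-BuLi (1.1 equiv), THF, −78 °C, 15 min; CuBr·SMe2 (1.2 equiv), −78 °C; prenyl bromide (2 equiv), −78 → 0 °C
Reagents that add atoms: prenyl bromide (1-bromo-3-methylbut-2-ene), CC(C)=CCBr
Why: Br/Li exchange at −78 °C is faster than deprotonation or silyl migration, and the arylcopper formed on transmetalation undergoes SN2 allylic substitution with prenyl bromide to give the linear prenyl group.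

Step 8
Reactants: 10 (±)-{1-[4,5-bis(methoxymethoxy)-2,3-bis(3-methylbut-2-en-1-yl)phenyl]ethoxy}(tert-butyl)dimethylsilane
Product: 11 (±)-1-[4,5-bis(methoxymethoxy)-2,3-bis(3-methylbut-2-en-1-yl)phenyl]ethanol
Conditions: TBAF (1.5 equiv), THF, rt; aqueous work-up
Reagents that add atoms: none
Why: Fluoride desilylation removes the TBS ether without touching MOM ethers or prenyl groups.

Step 9
Reactants: 11 (±)-1-[4,5-bis(methoxymethoxy)-2,3-bis(3-methylbut-2-en-1-yl)phenyl]ethanol
Product: 12 1-[4,5-bis(methoxymethoxy)-2,3-bis(3-methylbut-2-en-1-yl)phenyl]ethanone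
Conditions: Dess–Martin periodinane (1.3 equiv), CH2Cl2, 0 °C → rt
Reagents that add atoms: none
Why: Dess–Martin oxidation converts the benzylic secondary alcohol into the methyl ketone under neutral conditions that spare the trisubstituted alkenes and the acetals.

Step 10
Reactants: 13 2,4-dihydroxybenzaldehyde
Product: 14 2-hydroxy-4-(methoxymethoxy)benzaldehyde
Conditions: MOMCl (1.1 equiv), K2CO3 (1.2 equiv), acetone, rt
Reagents that add atoms: chloromethyl methyl ether (MOMCl), COCCl
Why: Selective O-alkylation of the more acidic 4-OH works because the 2-OH is tied up in a hydrogen bond to the aldehyde.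

Step 11
Reactants: 14 2-hydroxy-4-(methoxymethoxy)benzaldehyde
Product: 15 4-(methoxymethoxy)-2-(prop-2-en-1-yloxy)benzaldehyde
Conditions: allyl bromide (1.5 equiv), K2CO3 (2 equiv), DMF, 50 °C
Reagents that add atoms: allyl bromide, C=CCBr
Why: Williamson allylation caps the ortho phenol with a group that survives KOH and can later be removed under neutral, non-acidic conditions, so the aldehyde is not deactivated as a phenoxide in the condensation.

Step 12
Reactants: 12 1-[4,5-bis(methoxymethoxy)-2,3-bis(3-methylbut-2-en-1-yl)phenyl]ethanone; 15 4-(methoxymethoxy)-2-(prop-2-en-1-yloxy)benzaldehyde (1.2 equiv)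
Product: 17 (E)-1-[4,5-bis(methoxymethoxy)-2,3-bis(3-methylbut-2-en-1-yl)phenyl]-3-[4-(methoxymethoxy)-2-(prop-2-en-1-yloxy)phenyl]prop-2-en-1-one, via β-hydroxy ketone 16 (not isolated)
Conditions: KOH (3 equiv), EtOH, rt, 24 h
Reagents that add atoms: none
Why: Claisen–Schmidt aldol condensation of the methyl ketone enolate with the non-enolisable aldehyde, followed by E1cB loss of water, gives the E-chalcone; all protecting groups are base-stable.

Step 13
Reactants: 17 (E)-chalcone
Product: 19 1-[4,5-bis(methoxymethoxy)-2,3-bis(3-methylbut-2-en-1-yl)phenyl]-3-[4-(methoxymethoxy)-2-(prop-2-en-1-yloxy)phenyl]propan-1-one, via silyl enol ether 18 (not isolated)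
Conditions: [(Ph3P)CuH]6 (1 mol %), PhMe2SiH (1.5 equiv), toluene, rt; then K2CO3 (cat.), THF/H2O, rt
Reagents that add atoms: none
Why: Copper hydride conjugate reduction (Stryker type) delivers hydride only to the enone β-carbon, leaving the prenyl and allyl alkenes untouched.

Step 14
Reactants: 19 saturated ketone
Product: 20 (1S)-1-[4,5-bis(methoxymethoxy)-2,3-bis(3-methylbut-2-en-1-yl)phenyl]-3-[4-(methoxymethoxy)-2-(prop-2-en-1-yloxy)phenyl]propan-1-ol
Conditions: RuCl(p-cymene)[(S,S)-TsDPEN] (2 mol %), HCO2H/Et3N (5:2), EtOAc, 40 °C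
Reagents that add atoms: none
Why: Noyori–Ikariya asymmetric transfer hydrogenation of the aryl alkyl ketone with the (S,S) catalyst gives the (S)-carbinol (aryl group in the CH/π position of the transition state) and does not reduce isolated alkenes.

Step 15
Reactants: 20 (S)-allyl ether alcohol
Product: 21 (1S)-1-[4,5-bis(methoxymethoxy)-2,3-bis(3-methylbut-2-en-1-yl)phenyl]-3-[2-hydroxy-4-(methoxymethoxy)phenyl]propan-1-ol
Conditions: Pd(PPh3)4 (5 mol %), K2CO3 (3 equiv), MeOH (THF co-solvent), rt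
Reagents that add atoms: none
Why: Tsuji–Trost-type deallylation by zerovalent palladium ionises only the allyl aryl ether (methanol traps the π-allyl); the basic medium cannot ionise the benzylic alcohol, so the stereocentre is safe.

Step 16
Reactants: 21 (S)-phenol alcohol
Product: 22 (2R)-7-(methoxymethoxy)-2-[4,5-bis(methoxymethoxy)-2,3-bis(3-methylbut-2-en-1-yl)phenyl]-3,4-dihydro-2H-chromene
Conditions: PPh3 (1.5 equiv), DIAD (1.5 equiv), THF, 0 °C → rt
Reagents that add atoms: none
Why: Intramolecular Mitsunobu etherification: the phenol displaces the activated benzylic oxygen in a six-membered SN2 closure with inversion, turning the (S)-carbinol into the (2R)-flavan.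

Step 17
Reactants: 22 (2R)-tris-MOM flavan
Product: 23 (+)-(2R)-kazinol I
Conditions: HCl (1.25 M in MeOH, 6 equiv), MeOH, rt → 40 °C, argon; NaHCO3 quench
Reagents that add atoms: none
Why: Acid-catalysed transacetalisation to methanol removes the three aryl MOM ethers under conditions too mild to protonate the chroman oxygen or cyclise the ortho-prenyl catechol.

**Compound list**
1 | 5-bromovanillin (3-bromo-4-hydroxy-5-methoxybenzaldehyde) | COc1cc(C=O)cc(Br)c1O | starting material
2 | 2,3-dibromo-4-hydroxy-5-methoxybenzaldehyde | COc1cc(C=O)c(Br)c(Br)c1O | intermediate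
3 | 2,3-dibromo-4,5-dihydroxybenzaldehyde | O=Cc1cc(O)c(O)c(Br)c1Br | intermediate
4 | 2,3-dibromo-4,5-bis(methoxymethoxy)benzaldehyde | COCOc1cc(C=O)c(Br)c(Br)c1OCOC | intermediate
5 | (±)-1-[2,3-dibromo-4,5-bis(methoxymethoxy)phenyl]ethanol | CC(O)c1cc(OCOC)c(OCOC)c(Br)c1Br | intermediate
6 | (±)-tert-butyl{1-[2,3-dibromo-4,5-bis(methoxymethoxy)phenyl]ethoxy}dimethylsilane | CC(O[Si](C)(C)C(C)(C)C)c1cc(OCOC)c(OCOC)c(Br)c1Br | intermediate
7 | (±)-{2-bromo-3-[1-(tert-butyldimethylsilyloxy)ethyl]-5,6-bis(methoxymethoxy)phenyl}magnesium chloride (LiCl complex, not isolated) | CC(O[Si](C)(C)C(C)(C)C)c1cc(OCOC)c(OCOC)c([Mg]Cl)c1Br | intermediate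
8 | (±)-{1-[2-bromo-4,5-bis(methoxymethoxy)-3-(3-methylbut-2-en-1-yl)phenyl]ethoxy}(tert-butyl)dimethylsilane | CC(O[Si](C)(C)C(C)(C)C)c1cc(OCOC)c(OCOC)c(CC=C(C)C)c1Br | intermediate
9 | (±)-{6-[1-(tert-butyldimethylsilyloxy)ethyl]-3,4-bis(methoxymethoxy)-2-(3-methylbut-2-en-1-yl)phenyl}lithium (not isolated) | CC(O[Si](C)(C)C(C)(C)C)c1cc(OCOC)c(OCOC)c(CC=C(C)C)c1[Li] | intermediate
10 | (±)-{1-[4,5-bis(methoxymethoxy)-2,3-bis(3-methylbut-2-en-1-yl)phenyl]ethoxy}(tert-butyl)dimethylsilane | CC(O[Si](C)(C)C(C)(C)C)c1cc(OCOC)c(OCOC)c(CC=C(C)C)c1CC=C(C)C | intermediate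
11 | (±)-1-[4,5-bis(methoxymethoxy)-2,3-bis(3-methylbut-2-en-1-yl)phenyl]ethanol | CC(O)c1cc(OCOC)c(OCOC)c(CC=C(C)C)c1CC=C(C)C | intermediate
12 | 1-[4,5-bis(methoxymethoxy)-2,3-bis(3-methylbut-2-en-1-yl)phenyl]ethanone | CC(=O)c1cc(OCOC)c(OCOC)c(CC=C(C)C)c1CC=C(C)C | intermediate
13 | 2,4-dihydroxybenzaldehyde | O=Cc1ccc(O)cc1O | starting material
14 | 2-hydroxy-4-(methoxymethoxy)benzaldehyde | COCOc1ccc(C=O)c(O)c1 | intermediate
15 | 4-(methoxymethoxy)-2-(prop-2-en-1-yloxy)benzaldehyde | C=CCOc1cc(OCOC)ccc1C=O | intermediate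
16 | (±)-3-hydroxy-1-[4,5-bis(methoxymethoxy)-2,3-bis(3-methylbut-2-en-1-yl)phenyl]-3-[4-(methoxymethoxy)-2-(prop-2-en-1-yloxy)phenyl]propan-1-one (not isolated) | C=CCOc1cc(OCOC)ccc1C(O)CC(=O)c1cc(OCOC)c(OCOC)c(CC=C(C)C)c1CC=C(C)C | intermediate
17 | (E)-1-[4,5-bis(methoxymethoxy)-2,3-bis(3-methylbut-2-en-1-yl)phenyl]-3-[4-(methoxymethoxy)-2-(prop-2-en-1-yloxy)phenyl]prop-2-en-1-one | C=CCOc1cc(OCOC)ccc1/C=C/C(=O)c1cc(OCOC)c(OCOC)c(CC=C(C)C)c1CC=C(C)C | intermediate
18 | dimethylphenylsilyl enol ether of 19 (enol geometry not defined, not isolated) | C=CCOc1cc(OCOC)ccc1CC=C(O[Si](C)(C)c1ccccc1)c1cc(OCOC)c(OCOC)c(CC=C(C)C)c1CC=C(C)C | intermediate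
19 | 1-[4,5-bis(methoxymethoxy)-2,3-bis(3-methylbut-2-en-1-yl)phenyl]-3-[4-(methoxymethoxy)-2-(prop-2-en-1-yloxy)phenyl]propan-1-one | C=CCOc1cc(OCOC)ccc1CCC(=O)c1cc(OCOC)c(OCOC)c(CC=C(C)C)c1CC=C(C)C | intermediate
20 | (1S)-1-[4,5-bis(methoxymethoxy)-2,3-bis(3-methylbut-2-en-1-yl)phenyl]-3-[4-(methoxymethoxy)-2-(prop-2-en-1-yloxy)phenyl]propan-1-ol | C=CCOc1cc(OCOC)ccc1CC[C@H](O)c1cc(OCOC)c(OCOC)c(CC=C(C)C)c1CC=C(C)C | intermediate
21 | (1S)-1-[4,5-bis(methoxymethoxy)-2,3-bis(3-methylbut-2-en-1-yl)phenyl]-3-[2-hydroxy-4-(methoxymethoxy)phenyl]propan-1-ol | COCOc1ccc(CC[C@H](O)c2cc(OCOC)c(OCOC)c(CC=C(C)C)c2CC=C(C)C)c(O)c1 | intermediate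
22 | (2R)-7-(methoxymethoxy)-2-[4,5-bis(methoxymethoxy)-2,3-bis(3-methylbut-2-en-1-yl)phenyl]-3,4-dihydro-2H-chromene | CC(C)=CCc1c([C@H]2CCc3ccc(OCOC)cc3O2)cc(OCOC)c(OCOC)c1CC=C(C)C | intermediate
23 | (+)-(2R)-kazinol I | CC(C)=CCc1c([C@H]2CCc3ccc(O)cc3O2)cc(O)c(O)c1CC=C(C)C | target

**Totals**
Total step count: 17. Longest linear sequence: 15 steps (steps 1–9 and 12–17, from 1 to 23); the ring A aldehyde branch is 2 steps (10–11).

**Three steps most likely to fail, with fallbacks**

Step 6 (and its partner step 7): metalation of a vicinal dibromide risks aryne formation, the ring becomes very crowded, and α/γ selectivity of the allylic substitution must hold twice. Fallback, setting out from 4 and coming back at 11: the aldehyde-activated dibromide 4 is coupled twice in one operation with tributyl(3-methylbut-2-en-1-yl)stannane (3 equiv), Pd(PPh3)4 (10 mol %) and CsF in DMF at 90 °C (double Stille coupling, no aryl–metal species next to bromine) to give 4,5-bis(methoxymethoxy)-2,3-bis(3-methylbut-2-en-1-yl)benzaldehyde F1. Addition of MeMgBr in THF at −78 °C then gives 11 directly, bypassing steps 4–8.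

Step 16: the carbinol is benzylic to an electron-rich, ortho-substituted ring, so partial SN1 ionisation (loss of ee) or elimination to the styrene can compete with the SN2 closure. Fallback, setting out from 12 and coming back at 22, forms the C–O bond at the aryl carbon so that the stereocentre is never touched:
- Commercial 2-bromo-4-hydroxybenzaldehyde F2 is protected (MOMCl, K2CO3, acetone) to 2-bromo-4-(methoxymethoxy)benzaldehyde F3.
- KOH/EtOH condensation of F3 with 12 passes through the β-hydroxy ketone F4 to the (E)-bromochalcone F5.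
- [(Ph3P)CuH]6/PhMe2SiH reduction gives, through the silyl enol ether F6, the bromo ketone F7.
- RuCl(p-cymene)[(R,R)-TsDPEN] with HCO2H/Et3N gives the (R)-bromo alcohol F8.
- Pd(OAc)2 (3 mol %), 2-(di-tert-butylphosphino)-1,1′-binaphthyl (4 mol %) and Cs2CO3 in toluene at 70 °C close the ring by intramolecular aryl C–O coupling with retention, giving 22.

Step 17: protic acid may cyclise the 3′-prenyl group onto the neighbouring phenol or open the flavan at C2. Fallback, setting out from 22 and coming back at 23: TMSOTf (6 equiv) with 2,2′-bipyridyl (9 equiv) in CH2Cl2 at 0 °C → rt exchanges each aryl MOM ether for a silyl ether under nearly neutral conditions, giving the tris(trimethylsilyl) ether F9. Stirring with water at rt hydrolyses it to 23.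

**Further compounds**
F1 | step 6 | 4,5-bis(methoxymethoxy)-2,3-bis(3-methylbut-2-en-1-yl)benzaldehyde | O=Cc1cc(OCOC)c(OCOC)c(CC=C(C)C)c1CC=C(C)C
F2 | step 16 | 2-bromo-4-hydroxybenzaldehyde | O=Cc1ccc(O)cc1Br
F3 | step 16 | 2-bromo-4-(methoxymethoxy)benzaldehyde | COCOc1ccc(C=O)c(Br)c1
F4 | step 16 | (±)-3-[2-bromo-4-(methoxymethoxy)phenyl]-3-hydroxy-1-[4,5-bis(methoxymethoxy)-2,3-bis(3-methylbut-2-en-1-yl)phenyl]propan-1-one | COCOc1ccc(C(O)CC(=O)c2cc(OCOC)c(OCOC)c(CC=C(C)C)c2CC=C(C)C)c(Br)c1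
F5 | step 16 | (E)-3-[2-bromo-4-(methoxymethoxy)phenyl]-1-[4,5-bis(methoxymethoxy)-2,3-bis(3-methylbut-2-en-1-yl)phenyl]prop-2-en-1-one | COCOc1ccc(/C=C/C(=O)c2cc(OCOC)c(OCOC)c(CC=C(C)C)c2CC=C(C)C)c(Br)c1
F6 | step 16 | dimethylphenylsilyl enol ether of F7 (enol geometry not defined) | COCOc1ccc(CC=C(O[Si](C)(C)c2ccccc2)c2cc(OCOC)c(OCOC)c(CC=C(C)C)c2CC=C(C)C)c(Br)c1
F7 | step 16 | 3-[2-bromo-4-(methoxymethoxy)phenyl]-1-[4,5-bis(methoxymethoxy)-2,3-bis(3-methylbut-2-en-1-yl)phenyl]propan-1-one | COCOc1ccc(CCC(=O)c2cc(OCOC)c(OCOC)c(CC=C(C)C)c2CC=C(C)C)c(Br)c1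
F8 | step 16 | (1R)-3-[2-bromo-4-(methoxymethoxy)phenyl]-1-[4,5-bis(methoxymethoxy)-2,3-bis(3-methylbut-2-en-1-yl)phenyl]propan-1-ol | COCOc1ccc(CC[C@@H](O)c2cc(OCOC)c(OCOC)c(CC=C(C)C)c2CC=C(C)C)c(Br)c1
F9 | step 17 | (2R)-7-(trimethylsilyloxy)-2-[4,5-bis(trimethylsilyloxy)-2,3-bis(3-methylbut-2-en-1-yl)phenyl]-3,4-dihydro-2H-chromene | CC(C)=CCc1c([C@H]2CCc3ccc(O[Si](C)(C)C)cc3O2)cc(O[Si](C)(C)C)c(O[Si](C)(C)C)c1CC=C(C)C
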